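**Assumptions.** (S)-TRIP and (S,S)-ProPhenol are named for the sense of induction required (S at C6, R at C16); if the sense is reversed with these substrates, the mirror-image catalyst is used.
Numbering in names and comments: ring carbons C1–C10 as in labdanes, chain C11–C19 (C16 = lactone CH–O, C19 = lactone C=O), acid/ester carbon on C4 = C23.

## Retrosynthetic overview

1. Target ⇐ seco-diester 24: saponification, then acidification closes the butenolide (last ring) by lactonisation of a (Z)-γ-hydroxy enoate.
2. 24 ⇐ C12–C13 sp3–sp2 coupling of bicyclic triol 14 (through its primary C12–OH) with alkenyl bromide 22 (C16 set by catalytic alkynylation).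
3. 14 ⇐ hydration of 13 ⇐ radical bicyclisation of acyclic triene 12: rings A and B form together (C4–C5, then C9–C10), all ring stereocentres relayed from the single C6 carbinol.
4. 12 ⇐ two Negishi carboaluminations (both E-trisubstituted alkenes) around an enantioselective propargylation of enal 5 (sets C6), then radical allylation with methyl 2-(bromomethyl)acrylate.

## Route

Step 1
Reactants: 1 but-3-yn-1-ol
Product: 3 (2E)-3-methylpent-2-ene-1,5-diol, via alkenylalane 2 (not isolated)
Conditions: Me3Al (3 equiv), Cp2ZrCl2 (0.25 equiv), CH2Cl2, 0 °C→rt; evaporate; n-BuLi, THF, −78 °C; (CH2O)n, −78 °C→rt; aq. HCl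
Reagents that add atoms: trimethylaluminium C[Al](C)C; formaldehyde (as paraformaldehyde) C=O
Why: Zr-catalysed syn-methylalumination (Negishi carboalumination) fixes the E-trisubstituted alkene, and the derived alanate is hydroxymethylated with retention.

Step 2
Reactants: 3 (2E)-3-methylpent-2-ene-1,5-diol
Product: 4 (2E)-5-hydroxy-3-methylpent-2-enal
Conditions: activated MnO2 (15 equiv), CH2Cl2, rt
Reagents that add atoms: none
Why: MnO2 allylic oxidation touches only the allylic primary alcohol and leaves the homoallylic one.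

Step 3
Reactants: 4 (2E)-5-hydroxy-3-methylpent-2-enal
Product: 5 (2E)-5-iodo-3-methylpent-2-enal
Conditions: I2, PPh3, imidazole, CH2Cl2, 0 °C
Reagents that add atoms: iodine II
Why: Appel iodination of the remaining primary alcohol under near-neutral conditions that the enal tolerates.

Step 4
Reactants: 5 (2E)-5-iodo-3-methylpent-2-enal; 6 allenylboronic acid pinacol ester
Product: 7 (4S,5E)-8-iodo-6-methyloct-5-en-1-yn-4-ol
Conditions: (S)-TRIP (5 mol%), 4 Å MS, toluene, −20 °C
Reagents that add atoms: none
Why: chiral phosphoric acid-catalysed propargylation (SE2′ of the allenylboronate through a closed six-membered transition state) sets the C6 carbinol as S by catalyst control.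

Step 5
Reactants: 7 (4S,5E)-8-iodo-6-methyloct-5-en-1-yn-4-ol; 8 ethylene oxide
Product: 10 (3E,6S,7E)-10-iodo-4,8-dimethyldeca-3,7-diene-1,6-diol, via alkenylalane 9 (not isolated)
Conditions: Me3Al (3 equiv), Cp2ZrCl2 (0.3 equiv), (CH2Cl)2, rt; evaporate; MeLi, THF, −78 °C; ethylene oxide, −78→0 °C; aq. HCl
Reagents that add atoms: trimethylaluminium C[Al](C)C
Why: a second Negishi carboalumination gives the second E-alkene (C8=C9), and the alkenylalanate opens the epoxide with retention to append C11–C12.

Step 6
Reactants: 10 (3E,6S,7E)-10-iodo-4,8-dimethyldeca-3,7-diene-1,6-diol; 11 methyl 2-(bromomethyl)prop-2-enoate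
Product: 12 methyl (6E,8S,10E)-8,13-dihydroxy-6,10-dimethyl-2-methylidenetrideca-6,10-dienoate
Conditions: 11 (3 equiv), (Bu3Sn)2 (1.2 equiv), hν (sunlamp), benzene, rt
Reagents that add atoms: none
Why: ditin-mediated radical allyl transfer (SH2′): the primary alkyl radical adds to the acrylate CH2 and β-eliminates Br•, which tolerates both free hydroxyls and installs the 2-alkylacrylate.

Step 7
Reactants: 12 methyl (6E,8S,10E)-8,13-dihydroxy-6,10-dimethyl-2-methylidenetrideca-6,10-dienoate
Product: 13 bicyclic exo-methylene diol ester (trans-decalin; 4α-CO2Me, 4β-CH3, 5α-H, 6α-OH, 8-methylidene, 9β-CH2CH2OH, 10β-CH3)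
Conditions: Co(dmgBF2)2(H2O)2 (5 mol%), H2 (3 atm), benzene (0.02 M), 50 °C
Reagents that add atoms: none
Why: Proposed new method: the weak Co–H bond of the cobaloxime hydride transfers H• only to the acrylate CH2 (closest known reaction: cobaloxime/H2 hydrogen-atom-transfer cycloisomerisation of α-substituted acrylate dienes to monocycles); the electrophilic tertiary α-ester radical closes ring A 6-endo onto C5, the nucleophilic C10 radical closes ring B 6-endo onto C9 in a chair–chair array, and Co(II) removes a β-hydrogen from the C8 radical; the C6 hydroxyl stays equatorial (an axial one would clash with the C10 methyl) and hydrogen-bonds to the ester carbonyl in benzene, which directs attack to that face of C5 and holds the ester equatorial, so C4, C5, C9 and C10 all follow from C6 (E-alkenes give the trans fusion and the equatorial C9 chain).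

Step 8
Reactants: 13 bicyclic exo-methylene diol ester
Product: 14 bicyclic triol ester (as 13, but 8α-OH, 8β-CH3)
Conditions: Co(acac)2 (20 mol%), PhSiH3 (2 equiv), O2 (1 atm), THF, rt
Reagents that add atoms: dioxygen O=O
Why: Mukaiyama hydration: Markovnikov hydrogen-atom transfer gives the tertiary C8 radical (any ring-alkene isomer funnels to the same radical), which O2 traps from the α face opposite the axial C10 methyl to give the equatorial 8α-OH.

Step 9
Reactants: 15 pent-3-yn-1-ol
Product: 17 (3E)-4-bromopent-3-en-1-ol, via alkenylzirconocene 16 (not isolated)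
Conditions: Cp2Zr(H)Cl (2.5 equiv), THF, rt→40 °C; NBS, 0 °C; aq. HCl
Reagents that add atoms: N-bromosuccinimide O=C1CCC(=O)N1Br
Why: Schwartz hydrozirconation (syn addition, Zr equilibrates to the less hindered methyl-bearing carbon) and bromodezirconation with retention give the E-alkenyl bromide.

Step 10
Reactants: 17 (3E)-4-bromopent-3-en-1-ol
Product: 18 (3E)-4-bromopent-3-enal
Conditions: Dess–Martin periodinane, CH2Cl2, 0 °C; used crude
Reagents that add atoms: none
Why: Dess–Martin oxidation is non-basic, so the β,γ-unsaturated aldehyde does not slip into conjugation.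

Step 11
Reactants: 18 (3E)-4-bromopent-3-enal; 19 methyl prop-2-ynoate
Product: 20 methyl (4R,6E)-7-bromo-4-hydroxyoct-6-en-2-ynoate
Conditions: (S,S)-ProPhenol (10 mol%), Me2Zn (3 equiv), Ph3PO (20 mol%), toluene, 4 °C; aq. NH4Cl
Reagents that add atoms: none
Why: dinuclear zinc–ProPhenol-catalysed alkynylation of the aldehyde with the zinc acetylide of methyl propiolate sets the C16 carbinol as R by catalyst control.

Step 12
Reactants: 20 methyl (4R,6E)-7-bromo-4-hydroxyoct-6-en-2-ynoate
Product: 21 methyl (4R,6E)-7-bromo-4-(triethylsilyloxy)oct-6-en-2-ynoate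
Conditions: TESCl, imidazole, CH2Cl2, 0 °C
Reagents that add atoms: chlorotriethylsilane CC[Si](Cl)(CC)CC
Why: silyl ether formation keeps the carbinol from lactonising in the next step, so the side chain stays open-chain and base-stable until the end.

Step 13
Reactants: 21 methyl (4R,6E)-7-bromo-4-(triethylsilyloxy)oct-6-en-2-ynoate
Product: 22 methyl (2Z,4R,6E)-7-bromo-3-methyl-4-(triethylsilyloxy)octa-2,6-dienoate
Conditions: Me2CuLi (1.3 equiv), THF, −78 °C; aq. NH4Cl at −78 °C
Reagents that add atoms: lithium dimethylcuprate [Li+].C[Cu-]C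
Why: syn-carbocupration of the ynoate and cold protonation give the (Z)-β-methyl enoate (ester cis to C16), the geometry needed for butenolide closure; the alkenyl bromide is inert at −78 °C.

Step 14
Reactants: 14 bicyclic triol ester; 22 methyl (2Z,4R,6E)-7-bromo-3-methyl-4-(triethylsilyloxy)octa-2,6-dienoate
Product: 24 seco-diester (C23 methyl ester, 6α-OH, 8α-OH, 13E-alkene, 16R-OTES, 17Z-enoate methyl ester at C19), via NHC–alcohol adduct 23 (not isolated)
Conditions: 5,7-di-tert-butyl-3-phenylbenzoxazolium BF4 (1.2 equiv), pyridine, MTBE, rt; then 22 (1.5 equiv), [Ir(ppy)2(dtbbpy)]PF6 (1 mol%), NiBr2·dtbbpy (5 mol%), quinuclidine, DMA, blue LEDs, rt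
Reagents that add atoms: none
Why: Proposed new method: the primary C12–OH condenses selectively with the benzoxazolium salt, photocatalytic oxidation, deprotonation and β-scission release the C12 radical, and nickel couples it with the alkenyl bromide with retention of the E geometry; no electrophilic C12 species is formed, so the 8α-OH cannot close a tetrahydrofuran (closest known reactions: nickel/photoredox deoxygenative arylation of NHC-activated alcohols and decarboxylative alkenylation).

Step 15
Reactants: 24 seco-diester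
Product: 26 target CNP0387770.1, via dipotassium seco-dicarboxylate 25 (not isolated)
Conditions: KOH, DMSO–H2O (5:1), 80 °C; then 2 M HCl, THF, rt (pH ≈ 2)
Reagents that add atoms: potassium hydroxide [K+].[OH-]
Why: saponification of both methyl esters (the hindered C23 ester assisted by the neighbouring 6α-alkoxide) with loss of the silyl group, then acid-induced lactonisation of the (Z)-γ-hydroxy acid to the butenolide; C16 is not acidic in the open-chain carboxylate and the strained 23,6-lactone does not form.

## Compound list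

1 | but-3-yn-1-ol | C#CCCO | starting material
2 | (E)-[4-(dimethylalumanyloxy)-2-methylbut-1-en-1-yl]dimethylalumane | C[Al](C)/C=C(\C)CCO[Al](C)C | intermediate
3 | (2E)-3-methylpent-2-ene-1,5-diol | OC/C=C(\C)CCO | intermediate
4 | (2E)-5-hydroxy-3-methylpent-2-enal | O=C/C=C(\C)CCO | intermediate
5 | (2E)-5-iodo-3-methylpent-2-enal | O=C/C=C(\C)CCI | intermediate
6 | allenylboronic acid pinacol ester | C=C=CB1OC(C)(C)C(C)(C)O1 | starting material
7 | (4S,5E)-8-iodo-6-methyloct-5-en-1-yn-4-ol | C#CC[C@H](O)/C=C(\C)CCI | intermediate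
8 | ethylene oxide | C1CO1 | starting material
9 | [(1E,4S,5E)-4-(dimethylalumanyloxy)-8-iodo-2,6-dimethylocta-1,5-dien-1-yl]dimethylalumane | C[Al](C)/C=C(\C)C[C@H](O[Al](C)C)/C=C(\C)CCI | intermediate
10 | (3E,6S,7E)-10-iodo-4,8-dimethyldeca-3,7-diene-1,6-diol | OCC/C=C(\C)C[C@H](O)/C=C(\C)CCI | intermediate
11 | methyl 2-(bromomethyl)prop-2-enoate | C=C(CBr)C(=O)OC | starting material
12 | methyl (6E,8S,10E)-8,13-dihydroxy-6,10-dimethyl-2-methylidenetrideca-6,10-dienoate | OCC/C=C(\C)C[C@H](O)/C=C(\C)CCCC(=C)C(=O)OC | intermediate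
13 | bicyclic exo-methylene diol ester (4α-CO2Me, 4β-CH3, 5α-H, 6α-OH, 8-methylidene, 9β-CH2CH2OH, 10β-CH3) | OCC[C@@H]1[C@@]2(C)CCC[C@@](C)(C(=O)OC)[C@@H]2[C@@H](O)CC1=C | intermediate
14 | bicyclic triol ester (as 13, with 8α-OH and 8β-CH3) | OCC[C@@H]1[C@@]2(C)CCC[C@@](C)(C(=O)OC)[C@@H]2[C@@H](O)C[C@@]1(C)O | intermediate
15 | pent-3-yn-1-ol | CC#CCCO | starting material
16 | (E)-pent-2-en-2-yl zirconocene chloride carrying the O–Zr(Cl)Cp2 alkoxide at C5 | C/C(=C\CCO[Zr](Cl)(C1C=CC=C1)C1C=CC=C1)[Zr](Cl)(C1C=CC=C1)C1C=CC=C1 | intermediate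
17 | (3E)-4-bromopent-3-en-1-ol | OCC/C=C(\C)Br | intermediate
18 | (3E)-4-bromopent-3-enal | O=CC/C=C(\C)Br | intermediate
19 | methyl prop-2-ynoate | C#CC(=O)OC | starting material
20 | methyl (4R,6E)-7-bromo-4-hydroxyoct-6-en-2-ynoate | COC(=O)C#C[C@H](O)C/C=C(\C)Br | intermediate
21 | methyl (4R,6E)-7-bromo-4-(triethylsilyloxy)oct-6-en-2-ynoate | COC(=O)C#C[C@H](O[Si](CC)(CC)CC)C/C=C(\C)Br | intermediate
22 | methyl (2Z,4R,6E)-7-bromo-3-methyl-4-(triethylsilyloxy)octa-2,6-dienoate | COC(=O)/C=C(/C)[C@H](O[Si](CC)(CC)CC)C/C=C(\C)Br | intermediate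
23 | NHC–alcohol adduct (14 bound through O12 to C2 of 5,7-di-tert-butyl-3-phenyl-2,3-dihydrobenzoxazole) | O1C(OCC[C@@H]3[C@@]4(C)CCC[C@@](C)(C(=O)OC)[C@@H]4[C@@H](O)C[C@@]3(C)O)N(c2ccccc2)c2cc(C(C)(C)C)cc(C(C)(C)C)c12 | intermediate
24 | seco-diester (C23 and C19 methyl esters, 16R-OTES, 13E, 17Z) | COC(=O)/C=C(/C)[C@H](O[Si](CC)(CC)CC)C/C=C(\C)CC[C@@H]1[C@@]2(C)CCC[C@@](C)(C(=O)OC)[C@@H]2[C@@H](O)C[C@@]1(C)O | intermediate
25 | dipotassium seco-dicarboxylate (16R-OH free) | [K+].[K+].[O-]C(=O)/C=C(/C)[C@H](O)C/C=C(\C)CC[C@@H]1[C@@]2(C)CCC[C@@](C)(C([O-])=O)[C@@H]2[C@@H](O)C[C@@]1(C)O | intermediate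
26 | target CNP0387770.1 | CC1=CC(=O)O[C@@H]1C/C=C(\C)CC[C@@H]1[C@@]2(C)CCC[C@@](C)(C(=O)O)[C@@H]2[C@@H](O)C[C@@]1(C)O | target

## Step count

Total: 15 steps. Longest linear sequence: 10 steps (steps 1–8, 14, 15, from but-3-yn-1-ol); the side-chain branch is steps 9–13.

## Steps most likely to fail, with fallbacks

**Step 7 (radical bicyclisation).** Risks are isomerisation of the acrylate to the unreactive 2-methyl-2-enoate, stopping after one ring, and the ester ending up axial at C4 if the hydrogen bond does not control the first ring closure. The fallback sets out from 10 and returns at 14. Reductive Giese addition of iodide 10 to methyl methacrylate ((Me3Si)3SiH, AIBN, benzene, 80 °C) gives methyl (6E,8S,10E)-8,13-dihydroxy-2,6,10-trimethyltrideca-6,10-dienoate F1. Enolate bromination (LDA, THF, −78 °C, then CBr4) gives methyl (6E,8S,10E)-2-bromo-8,13-dihydroxy-2,6,10-trimethyltrideca-6,10-dienoate F2. Photoredox reduction of the C–Br bond (fac-Ir(ppy)3, blue LEDs, NaHCO3, MeCN–H2O) generates the same tertiary α-ester radical without any metal hydride; both rings close, Ir(IV) oxidises the C8 radical to the cation and water adds from the α face. This radical–polar crossover gives 14 directly and replaces steps 6–8.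

**Step 14 (deoxygenative alkenylation).** Risks are poor radical capture by nickel with an alkenyl bromide and competing activation of the C6 hydroxyl. The fallback sets out from 13 and returns at 24; it moves the handle to boron before the 8α-OH exists. Appel iodination of 13 (I2, PPh3, imidazole) gives the C12 iodide of the exo-methylene ester F3. Copper-catalysed borylation (CuI, PPh3, B2pin2, LiOtBu) gives the C12 pinacol boronate F4. Mukaiyama hydration as in step 8 gives the 8α-hydroxy boronate F5, which cannot cyclise onto C12. Suzuki–Miyaura coupling of F5 with 22 (Pd(OAc)2, RuPhos, K3PO4, toluene–H2O, 80 °C) gives 24; the open-chain silyloxy enoate tolerates the base.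

**Step 15 (global saponification and lactonisation).** Risk is that the hindered C23 methyl ester resists hydrolysis or that the forcing base damages the side chain. The fallback sets out from 24 and returns at 26. PPTS in MeOH removes the silyl group and the freed (Z)-γ-hydroxy enoate lactonises to the target methyl ester F6. LiI in refluxing EtOAc then cleaves the C23 ester by SN2 attack at the O–CH3 carbon, which leaves the butenolide closed and needs no hydroxide.

Further compounds
F1 | step 7 | methyl (6E,8S,10E)-8,13-dihydroxy-2,6,10-trimethyltrideca-6,10-dienoate (2RS) | OCC/C=C(\C)C[C@H](O)/C=C(\C)CCCC(C)C(=O)OC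
F2 | step 7 | methyl (6E,8S,10E)-2-bromo-8,13-dihydroxy-2,6,10-trimethyltrideca-6,10-dienoate (2RS) | OCC/C=C(\C)C[C@H](O)/C=C(\C)CCCC(C)(Br)C(=O)OC
F3 | step 14 | C12 iodide of the exo-methylene ester (13 with I in place of the C12 hydroxyl) | ICC[C@@H]1[C@@]2(C)CCC[C@@](C)(C(=O)OC)[C@@H]2[C@@H](O)CC1=C
F4 | step 14 | C12 pinacol boronate of the exo-methylene ester | CC1(C)OB(CC[C@@H]2[C@@]3(C)CCC[C@@](C)(C(=O)OC)[C@@H]3[C@@H](O)CC2=C)OC1(C)C
F5 | step 14 | 8α-hydroxy C12 pinacol boronate | CC1(C)OB(CC[C@@H]2[C@@]3(C)CCC[C@@](C)(C(=O)OC)[C@@H]3[C@@H](O)C[C@@]2(C)O)OC1(C)C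
F6 | step 15 | target methyl ester (butenolide closed, C23 CO2Me) | CC1=CC(=O)O[C@@H]1C/C=C(\C)CC[C@@H]1[C@@]2(C)CCC[C@@](C)(C(=O)OC)[C@@H]2[C@@H](O)C[C@@]1(C)O
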